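**Plan**

- Retrosynthesis: the three benzyl ethers, the 5'-acetate and the C3–OMe bond are removed first. Ring C is then cut at C4a–C4, C4–C3 and O1–C2 into a ring A 2-iodophenyl acetate, carbon monoxide and a ring B arylacetylene. The alkyne is cut at C1'–C(sp) back to a vanillin-derived aryl iodide.
- Enabling feature: C4 of ring C is a lone carbonyl carbon between C4a of ring A and the two-carbon unit C3–C2 that carries ring B, and O1 is a phenol oxygen ortho to C4a. C4 can therefore be CO inserted between an aryl iodide and a terminal alkyne.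
- Forward: the ring A iodide (2 steps) and the ring B alkyne (6 steps from vanillin) are made separately, and ring C closes in the three-component carbonylative annulation. C3 is then oxygenated and methylated, the 5'-methoxymethyl ether is exchanged for acetate, and the benzyl groups are removed last.
- Stereochemistry: the target has no stereocentre; only regiochemistry (two iodinations, 6-endo closure, C3 metalation) has to be controlled.

Key step: step 9

Remark on the chemistry: 3,5-bis(benzyloxy)phenol is taken as a catalogue compound, and the enaminones formed in the flask are drawn as E isomers although their push–pull double bond is configurationally labile.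

**Route**

Step 1
Reactants: 1 3,5-bis(benzyloxy)phenol
Product: 2 3,5-bis(benzyloxy)-2-iodophenol
Conditions: NIS (1.0 equiv), CH2Cl2, −20 to 0 °C, dark
Reagents that add atoms: N-iodosuccinimide, O=C1CCC(=O)N1I
Why: Electrophilic aromatic iodination of the phloroglucinol-type ring should go mainly ortho to the free hydroxyl, since C2 is less hindered than C4 between the two benzyloxy groups and is statistically doubled.

Step 2
Reactants: 2 3,5-bis(benzyloxy)-2-iodophenol
Product: 3 3,5-bis(benzyloxy)-2-iodophenyl acetate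
Conditions: Ac2O, pyridine, DMAP (cat.), CH2Cl2, rt
Reagents that add atoms: acetic anhydride, CC(=O)OC(C)=O
Why: DMAP-catalysed O-acylation of the phenol lowers the electron density at the C–I bond and masks the nucleophilic oxygen until the key step has formed the ynone.

Step 3
Reactants: 4 vanillin (4-hydroxy-3-methoxybenzaldehyde)
Product: 5 3-methoxy-4-(methoxymethoxy)benzaldehyde
Conditions: MOMCl, i-Pr2NEt, CH2Cl2, 0 °C to rt
Reagents that add atoms: chloromethyl methyl ether, COCCl
Why: Williamson-type O-alkylation of the acidic vanillin phenol gives a methoxymethyl acetal that is stable to base, amines and organolithium reagents.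

Step 4
Reactants: 5 3-methoxy-4-(methoxymethoxy)benzaldehyde
Product: 7 3-methoxy-4-(methoxymethoxy)phenol, via aryl formate 6 (not isolated)
Conditions: mCPBA, CH2Cl2, rt; then K2CO3 (cat.), MeOH, rt
Reagents that add atoms: 3-chloroperoxybenzoic acid, O=C(OO)c1cccc(Cl)c1
Why: Baeyer–Villiger (Dakin-type) oxidation with migration of the electron-rich aryl group gives the formate, which is cleaved by transesterification to the phenol that becomes the 2'-oxygen.

Step 5
Reactants: 7 3-methoxy-4-(methoxymethoxy)phenol
Product: 8 4-(benzyloxy)-2-methoxy-1-(methoxymethoxy)benzene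
Conditions: BnBr, K2CO3, DMF, rt
Reagents that add atoms: benzyl bromide, BrCc1ccccc1
Why: Williamson ether synthesis on the only free phenol differentiates the future 2'-oxygen (benzyl) from the future 5'-oxygen (methoxymethyl).

Step 6
Reactants: 8 4-(benzyloxy)-2-methoxy-1-(methoxymethoxy)benzene
Product: 9 1-(benzyloxy)-2-iodo-5-methoxy-4-(methoxymethoxy)benzene
Conditions: NIS, MeCN, rt, dark
Reagents that add atoms: N-iodosuccinimide, O=C1CCC(=O)N1I
Why: Electrophilic aromatic iodination of the 1,2,4-trialkoxybenzene should go para to the methoxy group and ortho to the benzyloxy group, the only unhindered position activated by two oxygen substituents, under acid-free conditions that spare the acetal.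

Step 7
Reactants: 9 1-(benzyloxy)-2-iodo-5-methoxy-4-(methoxymethoxy)benzene
Product: 10 {[2-(benzyloxy)-4-methoxy-5-(methoxymethoxy)phenyl]ethynyl}trimethylsilane
Conditions: ethynyltrimethylsilane, PdCl2(PPh3)2 (2 mol %), CuI (4 mol %), Et3N, THF, 50 °C
Reagents that add atoms: ethynyltrimethylsilane, C#C[Si](C)(C)C
Why: Sonogashira coupling of an aryl iodide with a silyl-capped acetylene installs the two-carbon unit at C1' without homocoupling of a free diyne.

Step 8
Reactants: 10 {[2-(benzyloxy)-4-methoxy-5-(methoxymethoxy)phenyl]ethynyl}trimethylsilane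
Product: 11 1-(benzyloxy)-2-ethynyl-5-methoxy-4-(methoxymethoxy)benzene
Conditions: K2CO3 (cat.), MeOH/THF, rt
Reagents that add atoms: none
Why: Base-catalysed protodesilylation of the alkynylsilane by methoxide frees the terminal alkyne and touches no other group.

Step 9
Reactants: 3 3,5-bis(benzyloxy)-2-iodophenyl acetate; 11 1-(benzyloxy)-2-ethynyl-5-methoxy-4-(methoxymethoxy)benzene; 12 carbon monoxide
Product: 16 5,7,2'-tris(benzyloxy)-4'-methoxy-5'-(methoxymethoxy)flavone, via acetoxy ynone 13 (not isolated), via acetoxy enaminone 14 (not isolated), via hydroxy enaminone 15 (not isolated)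
Conditions: 11 (1.3 equiv), PdCl2(PPh3)2 (5 mol %), dppp (5 mol %), thiourea (5 mol %), CO (balloon), Et2NH, 40 °C
Reagents that add atoms: none
Why: Zerovalent palladium formed in situ inserts into the C–I bond of 3, CO insertion gives the aroylpalladium iodide (divalent palladium), and copper-free coupling with the acetylide of 11 followed by reductive elimination gives ynone 13 with the C4a–C4 and C4–C3 bonds in place. Diethylamine then adds to the ynone to give enaminone 14 and cleaves the aryl acetate to 15, whose phenol adds to C2 and expels the amine, so ring C closes by a 6-endo-trig addition–elimination that forms O1–C2. The closest known reaction type is the palladium-catalysed carbonylative annulation of 2-iodophenols or their acetates with terminal arylacetylenes and CO in a secondary amine, which gives flavones. No stereocentre is formed. The step needs carbonylative rather than direct alkynylation and 6-endo rather than 5-exo (aurone) closure: the absence of copper under CO secures the first, and the acetate, which keeps the phenol masked until the amine has made the ynone an enaminone electrophilic only at C2, secures the second.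

Step 10
Reactants: 16 5,7,2'-tris(benzyloxy)-4'-methoxy-5'-(methoxymethoxy)flavone
Product: 19 5,7,2'-tris(benzyloxy)-3-hydroxy-4'-methoxy-5'-(methoxymethoxy)flavone, via 3-lithioflavone 17 (not isolated), via dimethyl flavon-3-ylboronate 18 (not isolated)
Conditions: LiN(iPr)2, THF, −78 °C; B(OMe)3, −78 to 0 °C; AcOH, 30% H2O2, 0 °C to rt
Reagents that add atoms: hydrogen peroxide, OO (oxygen at C3); trimethyl borate, COB(OC)OC (boron of 18 only, lost on oxidation)
Why: C3 is the only acidic ring C position, so lithiation with a lithium amide, borylation and oxidative boron-to-oxygen 1,2-shift (the known lithiation–borylation–oxidation route from flavones to flavonols) should deliver the 3-hydroxyl.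

Step 11
Reactants: 19 5,7,2'-tris(benzyloxy)-3-hydroxy-4'-methoxy-5'-(methoxymethoxy)flavone
Product: 20 5,7,2'-tris(benzyloxy)-3,4'-dimethoxy-5'-(methoxymethoxy)flavone
Conditions: MeI, K2CO3, DMF, rt
Reagents that add atoms: iodomethane, CI
Why: Williamson O-methylation of the only free hydroxyl, the enolic 3-OH, sets the 3-methoxy group.

Step 12
Reactants: 20 5,7,2'-tris(benzyloxy)-3,4'-dimethoxy-5'-(methoxymethoxy)flavone
Product: 21 5,7,2'-tris(benzyloxy)-5'-hydroxy-3,4'-dimethoxyflavone
Conditions: conc. HCl (cat.), MeOH/THF, 45 °C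
Reagents that add atoms: none
Why: Acid-catalysed acetal methanolysis removes the methoxymethyl group selectively, since benzyl and methyl aryl ethers are stable to dilute acid.

Step 13
Reactants: 21 5,7,2'-tris(benzyloxy)-5'-hydroxy-3,4'-dimethoxyflavone
Product: 22 5,7,2'-tris(benzyloxy)-3,4'-dimethoxyflavon-5'-yl acetate
Conditions: Ac2O, pyridine, DMAP (cat.), CH2Cl2, rt
Reagents that add atoms: acetic anhydride, CC(=O)OC(C)=O
Why: DMAP-catalysed acylation of the only free hydroxyl places the acetate unambiguously on the 5'-oxygen.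

Step 14
Reactants: 22 5,7,2'-tris(benzyloxy)-3,4'-dimethoxyflavon-5'-yl acetate
Product: 23 5,7,2',5'-tetrahydroxy-3,4'-dimethoxyflavone 5'-acetate
Conditions: H2 (1 atm), 10% Pd/C, EtOAc/THF, rt
Reagents that add atoms: none
Why: Catalytic hydrogenolysis cleaves the three benzyl aryl ethers under neutral aprotic conditions that should leave the aryl acetate, the methyl ethers and the chromone double bond intact, and the acetate cannot migrate to the para-disposed 2'-hydroxyl.

**Compound list**

1 | 3,5-bis(benzyloxy)phenol | Oc1cc(OCc2ccccc2)cc(OCc2ccccc2)c1 | starting material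
2 | 3,5-bis(benzyloxy)-2-iodophenol | Oc1cc(OCc2ccccc2)cc(OCc2ccccc2)c1I | intermediate
3 | 3,5-bis(benzyloxy)-2-iodophenyl acetate | CC(=O)Oc1cc(OCc2ccccc2)cc(OCc2ccccc2)c1I | intermediate
4 | vanillin (4-hydroxy-3-methoxybenzaldehyde) | COc1cc(C=O)ccc1O | starting material
5 | 3-methoxy-4-(methoxymethoxy)benzaldehyde | COCOc1ccc(C=O)cc1OC | intermediate
6 | 3-methoxy-4-(methoxymethoxy)phenyl formate | COCOc1ccc(OC=O)cc1OC | intermediate
7 | 3-methoxy-4-(methoxymethoxy)phenol | COCOc1ccc(O)cc1OC | intermediate
8 | 4-(benzyloxy)-2-methoxy-1-(methoxymethoxy)benzene | COCOc1ccc(OCc2ccccc2)cc1OC | intermediate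
9 | 1-(benzyloxy)-2-iodo-5-methoxy-4-(methoxymethoxy)benzene | COCOc1cc(I)c(OCc2ccccc2)cc1OC | intermediate
10 | {[2-(benzyloxy)-4-methoxy-5-(methoxymethoxy)phenyl]ethynyl}trimethylsilane | COCOc1cc(C#C[Si](C)(C)C)c(OCc2ccccc2)cc1OC | intermediate
11 | 1-(benzyloxy)-2-ethynyl-5-methoxy-4-(methoxymethoxy)benzene | C#Cc1cc(OCOC)c(OC)cc1OCc1ccccc1 | intermediate
12 | carbon monoxide | [C-]#[O+] | starting material
13 | 3,5-bis(benzyloxy)-2-{3-[2-(benzyloxy)-4-methoxy-5-(methoxymethoxy)phenyl]prop-2-ynoyl}phenyl acetate | CC(=O)Oc1cc(OCc2ccccc2)cc(OCc2ccccc2)c1C(=O)C#Cc1cc(OCOC)c(OC)cc1OCc1ccccc1 | intermediate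
14 | 3,5-bis(benzyloxy)-2-{(E)-3-[2-(benzyloxy)-4-methoxy-5-(methoxymethoxy)phenyl]-3-(diethylamino)prop-2-enoyl}phenyl acetate | CCN(CC)/C(c1cc(OCOC)c(OC)cc1OCc1ccccc1)=C/C(=O)c1c(OC(C)=O)cc(OCc2ccccc2)cc1OCc1ccccc1 | intermediate
15 | (E)-1-[2,4-bis(benzyloxy)-6-hydroxyphenyl]-3-[2-(benzyloxy)-4-methoxy-5-(methoxymethoxy)phenyl]-3-(diethylamino)prop-2-en-1-one | CCN(CC)/C(c1cc(OCOC)c(OC)cc1OCc1ccccc1)=C/C(=O)c1c(O)cc(OCc2ccccc2)cc1OCc1ccccc1 | intermediate
16 | 5,7,2'-tris(benzyloxy)-4'-methoxy-5'-(methoxymethoxy)flavone | COCOc1cc(-c2cc(=O)c3c(OCc4ccccc4)cc(OCc4ccccc4)cc3o2)c(OCc2ccccc2)cc1OC | intermediate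
17 | 5,7,2'-tris(benzyloxy)-3-lithio-4'-methoxy-5'-(methoxymethoxy)flavone | COCOc1cc(-c2oc3cc(OCc4ccccc4)cc(OCc4ccccc4)c3c(=O)c2[Li])c(OCc2ccccc2)cc1OC | intermediate
18 | dimethyl [5,7,2'-tris(benzyloxy)-4'-methoxy-5'-(methoxymethoxy)flavon-3-yl]boronate | COCOc1cc(-c2oc3cc(OCc4ccccc4)cc(OCc4ccccc4)c3c(=O)c2B(OC)OC)c(OCc2ccccc2)cc1OC | intermediate
19 | 5,7,2'-tris(benzyloxy)-3-hydroxy-4'-methoxy-5'-(methoxymethoxy)flavone | COCOc1cc(-c2oc3cc(OCc4ccccc4)cc(OCc4ccccc4)c3c(=O)c2O)c(OCc2ccccc2)cc1OC | intermediate
20 | 5,7,2'-tris(benzyloxy)-3,4'-dimethoxy-5'-(methoxymethoxy)flavone | COCOc1cc(-c2oc3cc(OCc4ccccc4)cc(OCc4ccccc4)c3c(=O)c2OC)c(OCc2ccccc2)cc1OC | intermediate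
21 | 5,7,2'-tris(benzyloxy)-5'-hydroxy-3,4'-dimethoxyflavone | COc1cc(OCc2ccccc2)c(-c2oc3cc(OCc4ccccc4)cc(OCc4ccccc4)c3c(=O)c2OC)cc1O | intermediate
22 | 5,7,2'-tris(benzyloxy)-3,4'-dimethoxyflavon-5'-yl acetate | COc1cc(OCc2ccccc2)c(-c2oc3cc(OCc4ccccc4)cc(OCc4ccccc4)c3c(=O)c2OC)cc1OC(C)=O | intermediate
23 | 5,7,2',5'-tetrahydroxy-3,4'-dimethoxyflavone 5'-acetate | COc1cc(O)c(-c2oc3cc(O)cc(O)c3c(=O)c2OC)cc1OC(C)=O | target

**Step count**

Total steps: 14. Longest linear sequence: 12 steps (steps 3 to 14, from vanillin); the ring A branch (steps 1 and 2) joins at step 9.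

**Steps most likely to fail**

Step 9 (key step).
- Risk: oxidative addition at a C–I bond flanked by two oxygen substituents is slow. Direct alkynylation without CO uptake (leading on to a benzofuran), capture of the aroylpalladium species by diethylamine as an amide, or early loss of the acetate followed by 5-exo closure could then compete.
- Fallback: ring C is built by the chalcone route, setting out from iodide 9 and returning at flavone 16. Iodine–magnesium exchange on 9 (i-PrMgCl·LiCl, THF, −20 °C) and quenching with DMF should give 2-(benzyloxy)-4-methoxy-5-(methoxymethoxy)benzaldehyde F1. Commercial 2',4',6'-trihydroxyacetophenone is dibenzylated (BnBr, K2CO3, DMF) to 1-[2,4-bis(benzyloxy)-6-hydroxyphenyl]ethanone F2. Claisen–Schmidt condensation of the two (KOH, EtOH, rt) should give (E)-1-[2,4-bis(benzyloxy)-6-hydroxyphenyl]-3-[2-(benzyloxy)-4-methoxy-5-(methoxymethoxy)phenyl]prop-2-en-1-one F3. Oxidative cyclisation of the 2'-hydroxychalcone (I2 cat., DMSO, 120 °C, short heating to spare the acetal) should then give 16.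

Step 10.
- Risk: the amide base may deprotonate a benzylic CH2 or an aryl position next to an oxygen substituent instead of C3, the borate may trap the anion incompletely, and the peroxide may over-oxidise the electron-rich flavonol.
- Fallback: the oxygen is brought in by epoxidation, setting out from flavone 16 and returning at flavonol 19. Dimethyldioxirane (acetone/CH2Cl2, 0 °C to rt) should epoxidise the C2=C3 bond to racemic 5,7-bis(benzyloxy)-2-[2-(benzyloxy)-4-methoxy-5-(methoxymethoxy)phenyl]-2,3-epoxychroman-4-one F4. A trace of p-TsOH in CH2Cl2 at rt should open the epoxide at C2 and, after loss of the C3 proton, give 19.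

Step 1.
- Risk: iodination may also occur at C4 between the two benzyloxy groups or run on to di-iodination, giving regioisomers that are hard to separate.
- Fallback: regiochemistry is fixed by directed ortho-metalation, setting out from phenol 1 and returning at iodophenol 2. Protection (MOMCl, NaH, DMF, 0 °C) should give 1,3-bis(benzyloxy)-5-(methoxymethoxy)benzene F5. Lithiation between the acetal and a benzyloxy group (n-BuLi, TMEDA, THF, −20 °C) and quenching with I2 should give 1,5-bis(benzyloxy)-2-iodo-3-(methoxymethoxy)benzene F6. Acetal methanolysis (HCl cat., MeOH, rt) then gives 2.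

**Further compounds**

F1 | step 9 | 2-(benzyloxy)-4-methoxy-5-(methoxymethoxy)benzaldehyde | COCOc1cc(C=O)c(OCc2ccccc2)cc1OC
F2 | step 9 | 1-[2,4-bis(benzyloxy)-6-hydroxyphenyl]ethanone | CC(=O)c1c(O)cc(OCc2ccccc2)cc1OCc1ccccc1
F3 | step 9 | (E)-1-[2,4-bis(benzyloxy)-6-hydroxyphenyl]-3-[2-(benzyloxy)-4-methoxy-5-(methoxymethoxy)phenyl]prop-2-en-1-one | O=C(/C=C/c1cc(OCOC)c(OC)cc1OCc1ccccc1)c1c(O)cc(OCc2ccccc2)cc1OCc1ccccc1
F4 | step 10 | 5,7-bis(benzyloxy)-2-[2-(benzyloxy)-4-methoxy-5-(methoxymethoxy)phenyl]-2,3-epoxychroman-4-one (racemic, one enantiomer drawn) | O=C1c2c(OCc3ccccc3)cc(OCc3ccccc3)cc2O[C@@]2(c3cc(OCOC)c(OC)cc3OCc3ccccc3)O[C@@H]12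
F5 | step 1 | 1,3-bis(benzyloxy)-5-(methoxymethoxy)benzene | COCOc1cc(OCc2ccccc2)cc(OCc2ccccc2)c1
F6 | step 1 | 1,5-bis(benzyloxy)-2-iodo-3-(methoxymethoxy)benzene | COCOc1cc(OCc2ccccc2)cc(OCc2ccccc2)c1I
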